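Readings and results were computed with made-up constants; the scatter is artificial.

Late in both earlier runs the target reading stands still, so what I need is the height of that plateau in the new flask, and first I ask which given number has to be known well.

| setting | maple | birch | flask |
|---|---|---|---|
| substrate | 0.17 M | 0.38 M | 0.25 M |
| gas | 39 mM (held) | 39 mM (held) | 39 mM (held) |
| remark | run made earlier | run made earlier |  |
| time |  |  | 10 min |

| run | time / min | substrate / % | target / % |
|---|---|---|---|
| maple | 0.417 | 55.8 | 20.6 |
| maple | 1.33 | 13.0 | 66.4 |
| maple | 2.50 | 0.7 | 75.3 |
| maple | 3.00 | 0 | 75.4 |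
| maple | 5.00 | 0 | 75.9 |
| maple | 6.00 | 0.1 | 75.6 |
| maple | 8.00 | 0 | 76.1 |
| birch | 1.00 | 25.4 | 31.6 |
| birch | 2.50 | 2.2 | 56.7 |
| birch | 3.00 | 0.8 | 57.4 |
| birch | 5.00 | 0.1 | 57.4 |
| birch | 6.00 | 0.4 | 57.6 |
| birch | 8.00 | 0.4 | 57.1 |

(readings scatter by 0.3 percentage points)

- at the start none of the gas is in solution
- a reading or a percentage of target counts all its forms, free or not
- the reaction counts as stopped when no species that holds the substrate changes by six tenths of a point or more over the second half of the time

* at 10 min, what has stopped the reaction, if anything has (forward and back rates have come level / it is still moving / all of the substrate has reacted)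
* conversion of substrate at 10 min
* amount of target at 10 min, in percent of the substrate charged

The time hardly needs knowing: in the maple run target goes from 75.4 % at 3.00 min to 76.1 % at 8.00 min, and the flask's 10 min lies later still. The gas stands at 39 mM in both runs and in the flask, so the readings cannot show what a change would do, and none is asked. The scatter of 0.3 percentage points is small against the 19 points between the two plateaus. But that gap comes with the charge, 0.17 M against 0.38 M, so the charge is the number that counts.

Substrate reads 0.4 % at 8.00 min in the birch run, so I take its reaction as finished and reckon with what it leaves. With y the plateau target as a fraction of the charge and c the charge, I define the waste ratio w = (1 − y)/y, which is selectivity turned upside down. Dividing by c gives the waste coefficient g, waste per target per unit of charge: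

maple: w = 0.314, w/c = 1.85 M⁻¹

birch: w = 0.751, w/c = 1.98 M⁻¹

mean: g = 1.91 M⁻¹

flask: y = 1/(1 + g c) = 67.7 %

I commit to that, with the substrate fully reacted.

The forecast says all of the substrate has reacted, with conversion 100 % and target 68 %, holding that “the reaction stops because substrate runs out”.

At 10 min the flask gives: all of the substrate has reacted, conversion 100 %, target 69.4 %.

    substrate ⇌ open intermediate (K = 19.0, k = 0.0220 s⁻¹)
    partner → second intermediate (k = 0.0650 s⁻¹)
    open intermediate + second intermediate → target (k = 4.30 M⁻¹ s⁻¹)
    2 open intermediate → homo product (k = 0.360 M⁻¹ s⁻¹)
    substrate + second intermediate → side product (k = 0.120 M⁻¹ s⁻¹)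
    crystals ⇌ target, rate k6*(cs6 - [target]) while solid is left; crystals form when [target] > cs6 (solubility = 8.10 mM, k = 1.40 s⁻¹)
    gas ⇌ partner, rate k7*(csat - [partner]) (kL = 1.30 s⁻¹)

That stands 1.7 points above my reckoning, and read back it makes w/c 1.76 M⁻¹ in this flask, against g of 1.91 M⁻¹. The neighbouring flask, with 1.0 M of substrate and the rest held, lies far beyond the charges g was read from. The same reckoning gives 34.3 %, and that flask gives 31.4 %, with substrate at 0 %. Its homo product holds the most of the charge, 64.5 %, while its side product holds 4.08 %.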